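A slow flask tempts you to read its last point as its end, and the north-east flask, at 80 °C, tests that temptation.

common to all: starting material 0.20 M; catalyst 14 mM

| flask | temperature | remark | time |
|---|---|---|---|
| north-east | 80 °C | the very flask that is asked about, followed so far |  |
| south | 86 °C | run made earlier |  |
| flask | 80 °C |  | 6.0 h |

| run | time / h | target / % | starting material / % |
|---|---|---|---|
| north-east | 0.417 | 7.1 | 76.5 |
| north-east | 1.33 | 16.2 | 47.5 |
| north-east | 2.00 | 19.8 | 35.4 |
| north-east | 3.00 | 22.0 | 25.4 |
| north-east | 5.00 | 22.5 | 16.8 |
| south | 0.417 | 8.8 | 68.9 |
| south | 1.33 | 18.8 | 37.5 |
| south | 2.00 | 22.2 | 26.9 |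
| south | 3.00 | 24.1 | 18.9 |
| south | 5.00 | 24.3 | 14.8 |

(scatter of a reading: 0.3 percentage points)

* target, in percent of the starting material first charged, at 6.0 h
* the remedy with the largest gain of target, or "none" below 2 percentage points (grey / violet / teal / green / none)
* target present, with what was taken out counted in, in percent of the starting material first charged, after grey
* target present, with what was taken out counted in, in percent of the starting material first charged, after teal

- grey: at 6.0 h take out 90% of the target then present, then wait 6.0 h
- violet: change nothing and wait 6.0 h more
- teal: at 6.0 h add catalyst, 100% of the amount charged, then wait 6.0 h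
- green: at 6.0 h raise the temperature by 25 K, then wait 6.0 h

- a species is counted by the starting material in it: one self-condensation product counts as two
- target taken out counts as made
- candidate steps: starting material + catalyst <-> target + catalyst; target <-> isomer of the product; isomer of the product + catalyst <-> starting material + catalyst; starting material <-> dormant form; 2 starting material -> self-condensation product
- additions bring no volume worth counting

A bench rule helps here: where target stops rising, what enters it equals what leaves it, so read target against starting material at that point. Call this the resting ratio q, target over starting material at the last reading. If the leak from target is small, q approximates the equilibrium constant of the catalysed step, a pre-equilibrium.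

    north-east: q = 22.5% / 16.8% = 1.34
    south: q = 24.3% / 14.8% = 1.64

The rule's border is flatness against the scatter. In the north-east run, target's step up to 3.00 h is 7.33 standard deviations, and its last step is 1.67. The ratio at 3.00 h, 0.866, is therefore no resting ratio, and the last reading has barely crossed the border.

The hotter south run has the larger q. My own reckoning stretches that trend to green and takes target plus starting material at the last reading as the pool, standing in for the flask at 6.0 h:

    hot q = 3.13
    pool = 39.3%
    green: pool × hot q / (1 + hot q) = 29.8%
    grey: taken out + (pool − taken out) × q / (1 + q) = 31.2%

Both beat the margin, but they differ by 1.4 percentage points, less than the margin, so I cannot part them.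

The forecast gives 22.3% now, 38% for grey and 21% for teal, and it picks grey. On heat it says “Green shifts the equilibrium little and speeds the leak, so no gain”, where my reckoning gains 7.3 points.

The flask holds 22.0% at 6.0 h. The best remedy is green, gaining 16 points, while grey gains 6.9 points and reaches 28.8%, and teal reaches 17.3%.

    starting material + catalyst ⇌ target + catalyst, rate k1*[starting material]*[catalyst] forward; the back reaction follows from the equilibrium constant (K = 1.30, k = 14.0 /M/h, Ea = 57.0 kJ/mol, ΔH = 37.0 kJ/mol)
    target ⇌ isomer of the product (K = 2.50, k = 0.0270 /h, Ea = 113 kJ/mol, ΔH = −90.0 kJ/mol)
    isomer of the product + catalyst ⇌ starting material + catalyst, rate k3*[catalyst]*[isomer of the product] forward; the back reaction follows from the equilibrium constant (k = 4.40 /M/h, Ea = 88.0 kJ/mol)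
    starting material ⇌ dormant form (K = 0.480, k = 0.0380 /h, Ea = 130 kJ/mol, ΔH = −57.0 kJ/mol)
    2 starting material → self-condensation product (k = 0.600 /M/h, Ea = 73.0 kJ/mol)
    (constants at 80 °C)

In this flask, the relaxation half-life of starting material and target by their step alone at 6.00 h, 2.00 h, is shorter than that of target and isomer of the product by their step alone, 18.3 h, which is long against 6.0 h. Carried to a later state, q reads as follows: at 60.0 h this flask holds 9.68% starting material, and q gives 13.0% target against 13.0% found. A neighbour flask with the same charge and temperature, read at 25 h, holds 11.1% starting material, and q gives 14.9% target against 15.3% found.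

All runs are calculated from invented constants.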